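**Plan**
- Retrosynthesis: the three benzyl ethers come off last; C2–H is traced back to C2–CO2H; the C2'–O bond is traced back to C2'–H through a lactone that ties the C2 carboxyl to ring B.
- Enabling feature: C2' of ring B is ortho to C1', the carbon bonded to C3 of ring C, so a carboxyl on the adjacent ring C atom C2 lies six atoms from C2'–H; the other ortho carbon, C6', is blocked by the side chain.
- Ring C is cut at O1–C2 and C2–C3 (ethyl oxalyl chloride) to a deoxybenzoin, and that at C3–C4 into two benzaldehydes; the side chain is cut at C6'–CH2 (prenyl bromide) and at its tertiary C–O bond (hydration).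
- Forward: prenylation of the ring B aldehyde, union of rings A and B through C3–C4, closure of ring C with the carboxyl in place, hydration, closure of the temporary lactone at C2', opening, loss of CO2, debenzylation.
- Stereochemistry: the target has no stereocentre, so none has to be set.

Key step: step 8

Remark: isoflavone numbering is used (ring A C5–C8, ring C O1–C4, ring B C1'–C6'); the aryl–chromone axis is taken as freely rotating, and 1 and 7 are taken as catalogue compounds.

**Route**

Step 1
Reactants: 1 4-(benzyloxy)-3-methoxybenzaldehyde; 2 1-bromo-3-methylbut-2-ene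
Product: 6 4-(benzyloxy)-3-methoxy-2-(3-methylbut-2-en-1-yl)benzaldehyde, via lithium amino alkoxide 3 (not isolated), via ortho-lithiated amino alkoxide 4 (not isolated), via prenylated amino alkoxide 5 (not isolated)
Conditions: Me2NCH2CH2NHMe, n-BuLi, THF, −20 °C; 1; n-BuLi (3 equiv), −20 °C; CuBr·SMe2 (10 mol %), 2 (excess), −78 °C → rt; H2O
Reagents that add atoms: 1-bromo-3-methylbut-2-ene 2, CC(C)=CCBr
Why: Directed ortho-metalation, in which the in situ α-amino alkoxide and the C3 methoxy group together should steer n-BuLi to the carbon between them, followed by copper-catalysed SN2 allylation of the aryllithium at the primary carbon of prenyl bromide; water releases the aldehyde.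

Step 2
Reactants: 7 4-(benzyloxy)-2-hydroxybenzaldehyde
Product: 8 4-(benzyloxy)-2-(methoxymethoxy)benzaldehyde
Conditions: MOMCl, i-Pr2NEt, CH2Cl2, 0 °C → rt
Reagents that add atoms: chloromethyl methyl ether, COCCl
Why: Williamson-type O-alkylation with the reactive α-chloro ether should mask the phenol as its methoxymethyl acetal for the basic olefination in step 4.

Step 3
Reactants: 8 4-(benzyloxy)-2-(methoxymethoxy)benzaldehyde
Product: 10 diphenyl {[4-(benzyloxy)-2-(methoxymethoxy)phenyl](phenylamino)methyl}phosphonate, via N-phenyl imine 9 (not isolated)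
Conditions: PhNH2, (PhO)2P(O)H, i-PrOH, rt
Reagents that add atoms: aniline, Nc1ccccc1; diphenyl phosphite, O=[PH](Oc1ccccc1)Oc1ccccc1
Why: Kabachnik–Fields reaction, in which the aldehyde condenses with aniline and the P–H bond adds across the imine to give the racemic α-anilino phosphonate, whose centre is lost in step 4.

Step 4
Reactants: 10 diphenyl {[4-(benzyloxy)-2-(methoxymethoxy)phenyl](phenylamino)methyl}phosphonate; 6 4-(benzyloxy)-3-methoxy-2-(3-methylbut-2-en-1-yl)benzaldehyde
Product: 13 1-[4-(benzyloxy)-2-hydroxyphenyl]-2-[4-(benzyloxy)-3-methoxy-2-(3-methylbut-2-en-1-yl)phenyl]ethan-1-one, via enamine 11 (not isolated), via MOM-protected ketone 12 (not isolated)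
Conditions: Cs2CO3, THF/i-PrOH, rt; then 2 M aq. HCl, THF/MeOH, 40 °C
Reagents that add atoms: water, O
Why: Horner–Wadsworth–Emmons olefination of the α-amino phosphonate carbanion with 6 should give an enamine whose acid hydrolysis leaves the carbonyl on the ring A side (deoxybenzoin), and the same acid cleaves the ortho methoxymethyl acetal.

Step 5
Reactants: 13 1-[4-(benzyloxy)-2-hydroxyphenyl]-2-[4-(benzyloxy)-3-methoxy-2-(3-methylbut-2-en-1-yl)phenyl]ethan-1-one; 14 ethyl chloro(oxo)acetate (ethyl oxalyl chloride)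
Product: 17 ethyl 7-(benzyloxy)-3-[4-(benzyloxy)-3-methoxy-2-(3-methylbut-2-en-1-yl)phenyl]-4-oxo-4H-chromene-2-carboxylate, via aryl ethyl oxalate 15 (not isolated), via 2-hydroxychromanone ester 16 (not isolated)
Conditions: 14 (2 equiv), pyridine, 0 °C → rt
Reagents that add atoms: ethyl chloro(oxo)acetate 14, CCOC(=O)C(=O)Cl
Why: Isoflavone-2-carboxylate synthesis by O-acylation of the phenol, Baker–Venkataraman-type intramolecular attack of the doubly activated methylene on the aryl ester carbonyl and dehydration, run while the side chain is still an alkene so that no hydroxyl competes for the acid chloride.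

Step 6
Reactants: 17 ethyl 7-(benzyloxy)-3-[4-(benzyloxy)-3-methoxy-2-(3-methylbut-2-en-1-yl)phenyl]-4-oxo-4H-chromene-2-carboxylate
Product: 18 ethyl 7-(benzyloxy)-3-[4-(benzyloxy)-2-(3-hydroxy-3-methylbutyl)-3-methoxyphenyl]-4-oxo-4H-chromene-2-carboxylate
Conditions: Co(acac)2 (20 mol %), PhSiH3, O2 (1 atm), i-PrOH/THF, rt
Reagents that add atoms: dioxygen, O=O
Why: Mukaiyama hydration, in which hydrogen-atom transfer from a cobalt hydride to the electron-rich trisubstituted alkene gives the tertiary radical that is trapped by O2 and reduced to the Markovnikov alcohol, while the tetrasubstituted, electron-poor C2=C3 bond should be too hindered to react.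

Step 7
Reactants: 18 ethyl 7-(benzyloxy)-3-[4-(benzyloxy)-2-(3-hydroxy-3-methylbutyl)-3-methoxyphenyl]-4-oxo-4H-chromene-2-carboxylate
Product: 19 7-(benzyloxy)-3-[4-(benzyloxy)-2-(3-hydroxy-3-methylbutyl)-3-methoxyphenyl]-4-oxo-4H-chromene-2-carboxylic acid
Conditions: LiOH·H2O (1.5 equiv), THF/H2O, 0 °C; then 1 M HCl
Reagents that add atoms: lithium hydroxide, [Li+].[OH-]
Why: Saponification of the activated chromone-2-carboxylate should be complete at 0 °C before hydroxide can add to C2 and open the pyranone.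

Step 8
Reactants: 19 7-(benzyloxy)-3-[4-(benzyloxy)-2-(3-hydroxy-3-methylbutyl)-3-methoxyphenyl]-4-oxo-4H-chromene-2-carboxylic acid
Product: 20 3,9-bis(benzyloxy)-1-(3-hydroxy-3-methylbutyl)-2-methoxy-6H,12H-chromeno[3,4-b]chromene-6,12-dione (lactone between the C2 carboxyl of ring C and the new C2' oxygen of ring B)
Conditions: Cu(OAc)2 (10 mol %), (PhCO2)2 (1.3 equiv), HFIP, 75 °C
Reagents that add atoms: none
Why: The carboxylate of 19 binds divalent copper and is oxidised by dibenzoyl peroxide to a copper-bound carboxyl O-radical (formally a trivalent copper carboxylate), which adds to C2' of ring B; one-electron oxidation and loss of the C2' proton from the cyclohexadienyl radical then restore the arene and leave the new C2'–O bond. The closest known reaction type is the copper/peroxide C–H lactonisation of 2-arylbenzoic acids and of (Z)-3-arylacrylic acids to benzocoumarins and coumarins, of which this 3-arylchromone-2-carboxylic acid is a vinylogous member. The six-membered lactone ring O–C(=O)–C2–C3–C1'–C2' closes in the 6-endo ortho mode, the twisted aryl–chromone axis holding the carboxyl oxygen over the face of ring B. No stereocentre is formed. The step needs attack at C2' and not at C6' or C1': C6' is blocked by the hydroxyalkyl chain, C2' is para to the C5' methoxy group and thus activated towards the electrophilic O-radical, and the 5-exo ipso adduct at C1' cannot rearomatise without losing the C4' benzyl group. It also needs the arene to win over the benzylic C–H bonds of the ethers and over the carbinol, which HFIP (1,1,1,3,3,3-hexafluoropropan-2-ol) should support by hydrogen bonding to these oxygens and so deactivating the adjacent C–H bonds towards hydrogen abstraction.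

Step 9
Reactants: 20 3,9-bis(benzyloxy)-1-(3-hydroxy-3-methylbutyl)-2-methoxy-6H,12H-chromeno[3,4-b]chromene-6,12-dione
Product: 22 methyl 7-(benzyloxy)-3-[2,4-bis(benzyloxy)-6-(3-hydroxy-3-methylbutyl)-5-methoxyphenyl]-4-oxo-4H-chromene-2-carboxylate, via phenol methyl ester 21 (not isolated)
Conditions: K2CO3, MeOH/DMF (1:4), rt; then BnBr, rt
Reagents that add atoms: methanol, CO; benzyl bromide, BrCc1ccccc1
Why: Transesterification of the strained aryl lactone by methoxide should give the methyl ester and the C2' phenoxide, which is trapped in the same flask by Williamson etherification before it can close back onto the ester, the tertiary alcohol being inert to K2CO3/BnBr.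

Step 10
Reactants: 22 methyl 7-(benzyloxy)-3-[2,4-bis(benzyloxy)-6-(3-hydroxy-3-methylbutyl)-5-methoxyphenyl]-4-oxo-4H-chromene-2-carboxylate
Product: 23 7-(benzyloxy)-3-[2,4-bis(benzyloxy)-6-(3-hydroxy-3-methylbutyl)-5-methoxyphenyl]-4-oxo-4H-chromene-2-carboxylic acid
Conditions: LiOH·H2O, THF/H2O, 0 °C → rt; then 1 M HCl
Reagents that add atoms: lithium hydroxide, [Li+].[OH-]
Why: Saponification of the methyl chromone-2-carboxylate should give a free acid that cannot relactonise because the C2' oxygen is now benzylated.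

Step 11
Reactants: 23 7-(benzyloxy)-3-[2,4-bis(benzyloxy)-6-(3-hydroxy-3-methylbutyl)-5-methoxyphenyl]-4-oxo-4H-chromene-2-carboxylic acid
Product: 24 7-(benzyloxy)-3-[2,4-bis(benzyloxy)-6-(3-hydroxy-3-methylbutyl)-5-methoxyphenyl]-4H-chromen-4-one
Conditions: Cu2O (10 mol %), 1,10-phenanthroline (20 mol %), NMP/quinoline (3:1), 170 °C
Reagents that add atoms: none
Why: Copper-catalysed protodecarboxylation, in which the copper carboxylate of the acid α to the ring oxygen should extrude CO2 and the C2–Cu bond is protonated, the catalytic counterpart of the thermal decarboxylation of isoflavone-2-carboxylic acids.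

Step 12
Reactants: 24 7-(benzyloxy)-3-[2,4-bis(benzyloxy)-6-(3-hydroxy-3-methylbutyl)-5-methoxyphenyl]-4H-chromen-4-one
Product: 25 kwakhurin hydrate, 3-[2,4-dihydroxy-6-(3-hydroxy-3-methylbutyl)-5-methoxyphenyl]-7-hydroxy-4H-chromen-4-one
Conditions: H2 (1 atm), Pd/C (10 %), EtOAc/MeOH, rt
Reagents that add atoms: none
Why: Catalytic hydrogenolysis of the three aryl benzyl ethers over palladium should leave the tertiary alcohol, the methyl ether and the chromone untouched if stopped after three equivalents of H2.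

**Compound list**

1 | 4-(benzyloxy)-3-methoxybenzaldehyde (O-benzylvanillin) | COc1cc(C=O)ccc1OCc1ccccc1 | starting material
2 | 1-bromo-3-methylbut-2-ene (prenyl bromide) | CC(C)=CCBr | starting material
3 | lithium [4-(benzyloxy)-3-methoxyphenyl]{[2-(dimethylamino)ethyl](methyl)amino}methanolate (racemic) | [Li+].[O-]C(N(C)CCN(C)C)c1ccc(OCc2ccccc2)c(OC)c1 | intermediate
4 | 2-lithio derivative of 3 (lithium on the ring carbon between the amino alkoxide and methoxy groups) | [Li+].[O-]C(N(C)CCN(C)C)c1ccc(OCc2ccccc2)c(OC)c1[Li] | intermediate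
5 | lithium [4-(benzyloxy)-3-methoxy-2-(3-methylbut-2-en-1-yl)phenyl]{[2-(dimethylamino)ethyl](methyl)amino}methanolate (racemic) | [Li+].[O-]C(N(C)CCN(C)C)c1ccc(OCc2ccccc2)c(OC)c1CC=C(C)C | intermediate
6 | 4-(benzyloxy)-3-methoxy-2-(3-methylbut-2-en-1-yl)benzaldehyde | COc1c(OCc2ccccc2)ccc(C=O)c1CC=C(C)C | intermediate
7 | 4-(benzyloxy)-2-hydroxybenzaldehyde | O=Cc1ccc(OCc2ccccc2)cc1O | starting material
8 | 4-(benzyloxy)-2-(methoxymethoxy)benzaldehyde | COCOc1cc(OCc2ccccc2)ccc1C=O | intermediate
9 | (E)-1-[4-(benzyloxy)-2-(methoxymethoxy)phenyl]-N-phenylmethanimine | COCOc1cc(OCc2ccccc2)ccc1/C=N/c1ccccc1 | intermediate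
10 | diphenyl {[4-(benzyloxy)-2-(methoxymethoxy)phenyl](phenylamino)methyl}phosphonate (racemic) | COCOc1cc(OCc2ccccc2)ccc1C(Nc1ccccc1)P(=O)(Oc1ccccc1)Oc1ccccc1 | intermediate
11 | N-{1-[4-(benzyloxy)-2-(methoxymethoxy)phenyl]-2-[4-(benzyloxy)-3-methoxy-2-(3-methylbut-2-en-1-yl)phenyl]ethenyl}aniline (E/Z mixture) | COCOc1cc(OCc2ccccc2)ccc1C(Nc1ccccc1)=Cc1ccc(OCc2ccccc2)c(OC)c1CC=C(C)C | intermediate
12 | 1-[4-(benzyloxy)-2-(methoxymethoxy)phenyl]-2-[4-(benzyloxy)-3-methoxy-2-(3-methylbut-2-en-1-yl)phenyl]ethan-1-one | COCOc1cc(OCc2ccccc2)ccc1C(=O)Cc1ccc(OCc2ccccc2)c(OC)c1CC=C(C)C | intermediate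
13 | 1-[4-(benzyloxy)-2-hydroxyphenyl]-2-[4-(benzyloxy)-3-methoxy-2-(3-methylbut-2-en-1-yl)phenyl]ethan-1-one | Oc1cc(OCc2ccccc2)ccc1C(=O)Cc1ccc(OCc2ccccc2)c(OC)c1CC=C(C)C | intermediate
14 | ethyl chloro(oxo)acetate (ethyl oxalyl chloride) | CCOC(=O)C(=O)Cl | starting material
15 | 5-(benzyloxy)-2-{[4-(benzyloxy)-3-methoxy-2-(3-methylbut-2-en-1-yl)phenyl]acetyl}phenyl ethyl oxalate | CCOC(=O)C(=O)Oc1cc(OCc2ccccc2)ccc1C(=O)Cc1ccc(OCc2ccccc2)c(OC)c1CC=C(C)C | intermediate
16 | ethyl 7-(benzyloxy)-3-[4-(benzyloxy)-3-methoxy-2-(3-methylbut-2-en-1-yl)phenyl]-2-hydroxy-4-oxochromane-2-carboxylate (racemic diastereomer mixture) | CCOC(=O)C1(O)Oc2cc(OCc3ccccc3)ccc2C(=O)C1c1ccc(OCc2ccccc2)c(OC)c1CC=C(C)C | intermediate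
17 | ethyl 7-(benzyloxy)-3-[4-(benzyloxy)-3-methoxy-2-(3-methylbut-2-en-1-yl)phenyl]-4-oxo-4H-chromene-2-carboxylate | CCOC(=O)c1oc2cc(OCc3ccccc3)ccc2c(=O)c1-c1ccc(OCc2ccccc2)c(OC)c1CC=C(C)C | intermediate
18 | ethyl 7-(benzyloxy)-3-[4-(benzyloxy)-2-(3-hydroxy-3-methylbutyl)-3-methoxyphenyl]-4-oxo-4H-chromene-2-carboxylate | CCOC(=O)c1oc2cc(OCc3ccccc3)ccc2c(=O)c1-c1ccc(OCc2ccccc2)c(OC)c1CCC(C)(C)O | intermediate
19 | 7-(benzyloxy)-3-[4-(benzyloxy)-2-(3-hydroxy-3-methylbutyl)-3-methoxyphenyl]-4-oxo-4H-chromene-2-carboxylic acid | OC(=O)c1oc2cc(OCc3ccccc3)ccc2c(=O)c1-c1ccc(OCc2ccccc2)c(OC)c1CCC(C)(C)O | intermediate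
20 | 3,9-bis(benzyloxy)-1-(3-hydroxy-3-methylbutyl)-2-methoxy-6H,12H-chromeno[3,4-b]chromene-6,12-dione | COc1c(OCc2ccccc2)cc2oc(=O)c3oc4cc(OCc5ccccc5)ccc4c(=O)c3c2c1CCC(C)(C)O | intermediate
21 | methyl 7-(benzyloxy)-3-[4-(benzyloxy)-2-hydroxy-6-(3-hydroxy-3-methylbutyl)-5-methoxyphenyl]-4-oxo-4H-chromene-2-carboxylate (present as its potassium phenoxide) | COC(=O)c1oc2cc(OCc3ccccc3)ccc2c(=O)c1-c1c(O)cc(OCc2ccccc2)c(OC)c1CCC(C)(C)O | intermediate
22 | methyl 7-(benzyloxy)-3-[2,4-bis(benzyloxy)-6-(3-hydroxy-3-methylbutyl)-5-methoxyphenyl]-4-oxo-4H-chromene-2-carboxylate | COC(=O)c1oc2cc(OCc3ccccc3)ccc2c(=O)c1-c1c(OCc2ccccc2)cc(OCc2ccccc2)c(OC)c1CCC(C)(C)O | intermediate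
23 | 7-(benzyloxy)-3-[2,4-bis(benzyloxy)-6-(3-hydroxy-3-methylbutyl)-5-methoxyphenyl]-4-oxo-4H-chromene-2-carboxylic acid | COc1c(OCc2ccccc2)cc(OCc2ccccc2)c(-c2c(C(=O)O)oc3cc(OCc4ccccc4)ccc3c2=O)c1CCC(C)(C)O | intermediate
24 | 7-(benzyloxy)-3-[2,4-bis(benzyloxy)-6-(3-hydroxy-3-methylbutyl)-5-methoxyphenyl]-4H-chromen-4-one | COc1c(OCc2ccccc2)cc(OCc2ccccc2)c(-c2coc3cc(OCc4ccccc4)ccc3c2=O)c1CCC(C)(C)O | intermediate
25 | kwakhurin hydrate, 3-[2,4-dihydroxy-6-(3-hydroxy-3-methylbutyl)-5-methoxyphenyl]-7-hydroxy-4H-chromen-4-one | COc1c(O)cc(O)c(-c2coc3cc(O)ccc3c2=O)c1CCC(C)(C)O | target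

**Step count and risks**

Total: 12 steps. Longest linear sequence: 11 steps (steps 2 to 12, from 7).

Steps most likely to fail: step 8, step 1, step 11.

Step 8. The carboxyl O-radical may lose CO2 before it cyclises, may abstract hydrogen from a benzylic ether position, or may attack C1' with loss of the C4' benzyl group (dearomatising spirocyclisation). The fallback gives up the radical pathway for a directed C–H palladation; it sets out from acid 19 and comes back at lactone 20. With Pd(OAc)2 (10 mol %), N-acetylglycine, PhI(OAc)2 and KOAc in t-BuOH at 80 °C, the carboxylate should steer divalent palladium to C2'–H by concerted metalation–deprotonation, giving a seven-membered palladacycle. PhI(OAc)2 then oxidises it to tetravalent palladium, and C–O reductive elimination closes the same lactone. No O-centred radical is involved and the site is fixed by the metallacycle, so the three processes above should not operate. The fallback makes no compound outside the compound list (F0).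

Step 1. Deprotonation at the benzylic OCH2 of the benzyl ether (followed by Wittig rearrangement), lithiation at a ring carbon other than the one between the two directing groups, or SN2' attack on prenyl bromide may divert the reaction. The fallback replaces metalation by an aromatic Claisen rearrangement. It sets out from no numbered compound but from a second catalogue aldehyde, 4-(benzyloxy)-3-hydroxybenzaldehyde F1, which takes the place of 1, and it comes back at aldehyde 6. O-Allylation (allyl bromide, K2CO3, DMF) should give 3-(allyloxy)-4-(benzyloxy)benzaldehyde F2. Heating in N,N-diethylaniline at about 190 °C should move the allyl group to the only free ortho carbon and give 2-allyl-4-(benzyloxy)-3-hydroxybenzaldehyde F3. O-Methylation (MeI, K2CO3, acetone) gives 2-allyl-4-(benzyloxy)-3-methoxybenzaldehyde F4. Cross-metathesis with 2-methylbut-2-ene (second-generation Grubbs catalyst, CH2Cl2, 40 °C) then turns the allyl into the prenyl group of 6.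

Step 11. At 170 °C the tertiary alcohol may dehydrate or the pyranone may open before CO2 is lost, or the hindered acid may not decarboxylate at all. The fallback removes the whole C2 carbon with its carboxyl and puts a new C2 in; it sets out from acid 23 and comes back at isoflavone 24. Boiling aqueous NaOH/EtOH should add hydroxide at C2, open ring C and cleave the resulting diketo acid (retro-Claisen) to oxalate and the deoxybenzoin 1-[4-(benzyloxy)-2-hydroxyphenyl]-2-[2,4-bis(benzyloxy)-6-(3-hydroxy-3-methylbutyl)-5-methoxyphenyl]ethan-1-one F5. Heating F5 with N,N-dimethylformamide dimethyl acetal in toluene at 100 °C should give the enaminone 1-[4-(benzyloxy)-2-hydroxyphenyl]-2-[2,4-bis(benzyloxy)-6-(3-hydroxy-3-methylbutyl)-5-methoxyphenyl]-3-(dimethylamino)prop-2-en-1-one F6, which is not isolated. F6 closes onto the phenol with loss of dimethylamine to give 24.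

**Further compounds**

F0 | step 8 | none | none
F1 | step 1 | 4-(benzyloxy)-3-hydroxybenzaldehyde | O=Cc1ccc(OCc2ccccc2)c(O)c1
F2 | step 1 | 3-(allyloxy)-4-(benzyloxy)benzaldehyde | C=CCOc1cc(C=O)ccc1OCc1ccccc1
F3 | step 1 | 2-allyl-4-(benzyloxy)-3-hydroxybenzaldehyde | C=CCc1c(O)c(OCc2ccccc2)ccc1C=O
F4 | step 1 | 2-allyl-4-(benzyloxy)-3-methoxybenzaldehyde | C=CCc1c(OC)c(OCc2ccccc2)ccc1C=O
F5 | step 11 | 1-[4-(benzyloxy)-2-hydroxyphenyl]-2-[2,4-bis(benzyloxy)-6-(3-hydroxy-3-methylbutyl)-5-methoxyphenyl]ethan-1-one | COc1c(OCc2ccccc2)cc(OCc2ccccc2)c(CC(=O)c2ccc(OCc3ccccc3)cc2O)c1CCC(C)(C)O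
F6 | step 11 | 1-[4-(benzyloxy)-2-hydroxyphenyl]-2-[2,4-bis(benzyloxy)-6-(3-hydroxy-3-methylbutyl)-5-methoxyphenyl]-3-(dimethylamino)prop-2-en-1-one | COc1c(OCc2ccccc2)cc(OCc2ccccc2)c(C(=CN(C)C)C(=O)c2ccc(OCc3ccccc3)cc2O)c1CCC(C)(C)O
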